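**Plan**

- Retrosynthesis: the C3–aroyl bond, the bridgehead C1–prenyl bond, the C7–prenyl bond (taken back to C7–O) and the C2 carbonyl are removed first. The bicycle is then opened at C1–C8, and the monocycle is cut at C5–C6 (epoxy bromide) and at the aryl–prenyl bond.
- Enabling feature: in the bicyclo[3.3.1]nonane (bridgeheads C1/C5; ring A = C1–C2–C3–C4–C5–C9; ring B = C1–C8–C7–C6–C5–C9) the gem-dimethyl carbon C8 lies between C7 and bridgehead C1. C5 is quaternary and, at the enol ether level, carries two like arms (C4=C3 and C9=C1), so a C7–C8 epoxide hung on C5 through C6 can be opened at C8 by enol carbon C1.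
- Forward: ring A is the ring of 1,3-dimethoxybenzene (C-prenylation, Birch reduction); C5 becomes quaternary by alkylation with an epoxy bromide; ring B closes in step 6. Then C2 is oxidised, C7–O is exchanged for exo-prenyl, C1 is prenylated, C3 is aroylated, and the methyl and silyl groups are removed.
- Stereochemistry: the only external source is the Sharpless epoxidation of prenol. Its (R) centre (future C7) selects one of the two diastereotopic enol ether arms and so fixes C1 and C5. C7 is later re-set as exo by radical allylation on the convex face, and the bridgehead alkylation can only go with retention.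

Key step: step 6

Remark (numbering and configuration): all positions use the bicyclo[3.3.1]nonane numbering above; in 12–28, seen from the exo face of ring B (the face away from the C2–C3–C4 bridge), C9→C1→C8→C7→C6→C5 runs counterclockwise. "Prenyl" = 3-methylbut-2-en-1-yl.

Remark (chemistry): the C9 oxocarbenium ion formed on ring closure is assumed to be trapped by the neighbouring 7-exo oxygen, so the cyclization product is written and carried as the bridged methyl ketal 13 (C9 carbonyl and C7–OH masked together). The free 7-hydroxy-9-ketone is released in step 8, once ring A is a vinylogous ester and tolerates aqueous acid.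

**Step 1**
Reactants: 1 1,3-dimethoxybenzene; 2 1-bromo-3-methylbut-2-ene (prenyl bromide)
Product: 4 1,3-dimethoxy-2-(3-methylbut-2-en-1-yl)benzene, via aryllithium 3 (not isolated)
Conditions: n-BuLi, THF, 0 °C to rt; then 2, 0 °C to rt
Reagents that add atoms: none
Why: Directed ortho-metalation takes place at C2 between the two methoxy groups, and the aryllithium displaces bromide at the primary carbon of the allylic halide (SN2 alkylation); no stereocentre is formed.

**Step 2**
Reactants: 4 1,3-dimethoxy-2-(3-methylbut-2-en-1-yl)benzene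
Product: 5 1,5-dimethoxy-6-(3-methylbut-2-en-1-yl)cyclohexa-1,4-diene
Conditions: Li, liq. NH3, THF, t-BuOH, −78 to −33 °C; NH4Cl
Reagents that add atoms: none
Why: Birch reduction of a 1,3-dialkoxyarene leaves both methoxy groups on sp2 carbons and protonates the carbon between them and the one para to it, giving the unconjugated bis(enol ether); the isolated trisubstituted alkene is not reduced.

**Step 3**
Reactants: 6 3-methylbut-2-en-1-ol
Product: 7 [(2R)-3,3-dimethyloxiran-2-yl]methanol
Conditions: Ti(OiPr)4 (cat.), D-(−)-diisopropyl tartrate (cat.), t-BuOOH, 4 Å MS, CH2Cl2, −20 °C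
Reagents that add atoms: tert-butyl hydroperoxide, CC(C)(C)OO
Why: Katsuki–Sharpless asymmetric epoxidation of a primary allylic alcohol; the D-(−)-tartrate complex should deliver oxygen to the alkene face that gives the (2R)-epoxy alcohol (the L-(+) ligand gives 2S).

**Step 4**
Reactants: 7 [(2R)-3,3-dimethyloxiran-2-yl]methanol
Product: 9 (3S)-3-(bromomethyl)-2,2-dimethyloxirane, via epoxy mesylate 8 (not isolated)
Conditions: MsCl, Et3N, THF, −20 °C; then LiBr, 0 °C to rt
Reagents that add atoms: lithium bromide, [Li+].[Br-]
Why: Sulfonylation of the primary alcohol and Finkelstein-type SN2 displacement by bromide at the primary carbon leave the oxirane centre untouched; the descriptor changes from R to S only because CH2Br outranks CMe2.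

**Step 5**
Reactants: 5 1,5-dimethoxy-6-(3-methylbut-2-en-1-yl)cyclohexa-1,4-diene; 9 (3S)-3-(bromomethyl)-2,2-dimethyloxirane
Product: 11 6-{[(2R)-3,3-dimethyloxiran-2-yl]methyl}-1,5-dimethoxy-6-(3-methylbut-2-en-1-yl)cyclohexa-1,4-diene, via dienyllithium 10 (not isolated)
Conditions: s-BuLi, THF, −78 °C; then 9, −78 to −20 °C
Reagents that add atoms: none
Why: The doubly allylic C–H flanked by the two methoxy-bearing carbons is removed, and the pentadienyl anion is alkylated at its central carbon by the primary bromide (Birch-diene alkylation). This creates the quaternary carbon that becomes C5, which is not yet stereogenic because the two ring arms are identical, and the oxirane centre is carried through unchanged.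

**Step 6**
Reactants: 11 6-{[(2R)-3,3-dimethyloxiran-2-yl]methyl}-1,5-dimethoxy-6-(3-methylbut-2-en-1-yl)cyclohexa-1,4-diene
Product: 13 7,9-epoxy-4,9-dimethoxy-8,8-dimethyl-5-(3-methylbut-2-en-1-yl)bicyclo[3.3.1]non-3-ene (bridged methyl ketal of the 7-exo-hydroxy-9-ketone), via oxocarbenium triflate 12 (not isolated)
Conditions: TMSOTf (0.2 equiv), 2,6-lutidine (0.3 equiv), CH2Cl2, −78 °C; Et3N, aq. NaHCO3
Reagents that add atoms: none
Why: Silylation of the oxirane oxygen makes the tertiary carbon C8 cationoid, and the β-carbon (C1) of one methyl enol ether attacks it anti to the breaking C8–O bond; this is a Lewis-acid epoxide-opening cation–enol ether cyclization, the known way of turning alkylated Birch dienes into bicyclo[3.3.1]nonanes. Ring B (C1–C8–C7–C6–C5–C9) closes in the 6-endo mode with respect to the oxirane, preferred over 5-exo attack at C7 because positive charge develops at the tertiary centre; the C9 methoxy-oxocarbenium ion 12 is then captured 5-exo by the C7 silyloxy oxygen, and loss of Me3Si+ returns the catalyst and leaves ketal 13. C7 keeps the (R) configuration of the oxirane because its C–O bond is never broken. C1 and C5 are set together by the choice of arm, and that choice is made by C7: only one arm can reach C8 from the backside through a chair-like ring B with the C7–O bond equatorial and antiperiplanar to the forming C1–C8 bond, whereas the other arm would need a boat. The ketal carbon C9 has no freedom, since the oxygen bridge can only span the C6–C7–C8 side. The step needs group selection between the two diastereotopic arms and endo rather than exo opening; the single oxirane stereocentre and the tertiary nature of C8 secure these, and 2,6-lutidine keeps the medium free of protic acid so that the enol ethers survive.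

**Step 7**
Reactants: 13 7,9-epoxy-4,9-dimethoxy-8,8-dimethyl-5-(3-methylbut-2-en-1-yl)bicyclo[3.3.1]non-3-ene
Product: 14 7,9-epoxy-4,9-dimethoxy-8,8-dimethyl-5-(3-methylbut-2-en-1-yl)bicyclo[3.3.1]non-3-en-2-one
Conditions: t-BuOOH, PhI(OAc)2, K2CO3, butyl butyrate, −20 °C
Reagents that add atoms: tert-butyl hydroperoxide, CC(C)(C)OO
Why: Radical allylic oxidation (tert-butylperoxyl radical abstracts H from C2, the allyl peroxide collapses in a Kornblum–DeLaMare manner) should take the C2 methylene first, because the enol ether methoxy group stabilises that allyl radical more than anything in the unactivated prenyl group; no stereocentre is touched.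

**Step 8**
Reactants: 14 7,9-epoxy-4,9-dimethoxy-8,8-dimethyl-5-(3-methylbut-2-en-1-yl)bicyclo[3.3.1]non-3-en-2-one
Product: 15 7-exo-hydroxy-4-methoxy-8,8-dimethyl-5-(3-methylbut-2-en-1-yl)bicyclo[3.3.1]non-3-ene-2,9-dione
Conditions: 0.5 M aq. HCl, THF, 0 °C to rt
Reagents that add atoms: water, O
Why: Acid-catalysed ketal hydrolysis: protonation of the bridging oxygen opens the strained oxa-bridge to the C9 oxocarbenium ion, and water then methanol loss give the ketone and the free 7-exo alcohol with C7 unchanged; the vinylogous ester, whose C4 is shielded by the quaternary C5, should survive dilute acid at room temperature.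

**Step 9**
Reactants: 15 7-exo-hydroxy-4-methoxy-8,8-dimethyl-5-(3-methylbut-2-en-1-yl)bicyclo[3.3.1]non-3-ene-2,9-dione
Product: 18 O-[7-exo-4-methoxy-8,8-dimethyl-5-(3-methylbut-2-en-1-yl)-2,9-dioxobicyclo[3.3.1]non-3-en-7-yl] S-methyl carbonodithioate, via sodium alkoxide 16 (not isolated), via sodium xanthate 17 (not isolated)
Conditions: NaH, THF, 0 °C; CS2, 0 °C to rt; then MeI
Reagents that add atoms: carbon disulfide, S=C=S; iodomethane, CI
Why: Xanthate formation (alkoxide addition to CS2, then S-methylation) keeps the C7 configuration, and the substrate has no enolisable C–H for sodium hydride to remove (C1 is a bridgehead, C5 is quaternary).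

**Step 10**
Reactants: 18 the S-methyl xanthate of 15
Product: 19 7-exo-allyl-4-methoxy-8,8-dimethyl-5-(3-methylbut-2-en-1-yl)bicyclo[3.3.1]non-3-ene-2,9-dione
Conditions: allylSnBu3 (excess), AIBN (cat.), toluene, 85 °C
Reagents that add atoms: allyltributylstannane, C=CC[Sn](CCCC)(CCCC)CCCC
Why: Keck radical allylation: the tin radical adds to the thiocarbonyl, β-scission of the C7–O bond (Barton–McCombie mode) gives the secondary C7 radical, and this adds to the allylstannane with expulsion of the chain-carrying tin radical; attack on the exo face of ring B, away from the C2–C3–C4 bridge, should place the allyl group in the equatorial 7-exo position of the target.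

**Step 11**
Reactants: 19 7-exo-allyl-4-methoxy-8,8-dimethyl-5-(3-methylbut-2-en-1-yl)bicyclo[3.3.1]non-3-ene-2,9-dione
Product: 20 4-methoxy-8,8-dimethyl-5,7-exo-bis(3-methylbut-2-en-1-yl)bicyclo[3.3.1]non-3-ene-2,9-dione
Conditions: Grubbs II (5 mol %), 2-methylbut-2-ene/CH2Cl2, 40 °C
Reagents that add atoms: 2-methylbut-2-ene, CC=C(C)C
Why: Olefin cross-metathesis of the monosubstituted allyl terminus with 2-methylbut-2-ene turns allyl into prenyl; the existing prenyl group and the vinylogous ester alkene are poor metathesis partners (exchange at prenyl is degenerate), and no stereocentre is involved.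

**Step 12**
Reactants: 20 4-methoxy-8,8-dimethyl-5,7-exo-bis(3-methylbut-2-en-1-yl)bicyclo[3.3.1]non-3-ene-2,9-dione; 2 1-bromo-3-methylbut-2-ene
Product: 22 4-methoxy-8,8-dimethyl-1,5,7-exo-tris(3-methylbut-2-en-1-yl)bicyclo[3.3.1]non-3-ene-2,9-dione, via bridgehead organolithium 21 (not isolated)
Conditions: LDA, THF, −78 °C; then 2, −78 °C to rt
Reagents that add atoms: none
Why: Bridgehead lithiation–alkylation: C1–H lies between the C2 and C9 carbonyl groups and is removed to give a non-enolisable, configurationally fixed carbanion that is alkylated by the allylic bromide; substitution at a bridgehead can only occur with retention, so C1 keeps the sense set in step 6.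

**Step 13**
Reactants: 23 3,4-dihydroxybenzoic acid
Product: 24 tert-butyldimethylsilyl 3,4-bis(tert-butyldimethylsilyloxy)benzoate
Conditions: TBSCl, imidazole, DMF, rt
Reagents that add atoms: tert-butyldimethylsilyl chloride, CC(C)(C)[Si](C)(C)Cl
Why: Exhaustive silylation masks the catechol as base-stable aryl silyl ethers and leaves the acid as a silyl ester ready for activation.

**Step 14**
Reactants: 24 tert-butyldimethylsilyl 3,4-bis(tert-butyldimethylsilyloxy)benzoate
Product: 25 3,4-bis(tert-butyldimethylsilyloxy)benzoyl chloride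
Conditions: (COCl)2, DMF (cat.), CH2Cl2, 0 °C to rt
Reagents that add atoms: oxalyl chloride, O=C(Cl)C(=O)Cl
Why: A silyl ester is converted directly into the acid chloride by oxalyl chloride with catalytic DMF (Vilsmeier-type activation) without forming HCl, so the aryl silyl ethers should stay in place.

**Step 15**
Reactants: 22 4-methoxy-8,8-dimethyl-1,5,7-exo-tris(3-methylbut-2-en-1-yl)bicyclo[3.3.1]non-3-ene-2,9-dione; 25 3,4-bis(tert-butyldimethylsilyloxy)benzoyl chloride
Product: 27 3-[3,4-bis(tert-butyldimethylsilyloxy)benzoyl]-4-methoxy-8,8-dimethyl-1,5,7-exo-tris(3-methylbut-2-en-1-yl)bicyclo[3.3.1]non-3-ene-2,9-dione, via vinyllithium 26 (not isolated)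
Conditions: LiTMP (from n-BuLi and 2,2,6,6-tetramethylpiperidine), THF, −78 °C; then 25, −78 to −40 °C
Reagents that add atoms: none
Why: α-Lithiation of the β-alkoxy enone at the vinylic position C3 (the only acidic C–H left) by the hindered amide base, followed by C-acylation of the vinyllithium with the acid chloride, installs the aroyl group; no stereocentre is formed or disturbed.

**Step 16**
Reactants: 27 the bis-silylated O-methyl precursor
Product: 28 aristophenone A
Conditions: LiOH·H2O, 1,4-dioxane/H2O (degassed, Ar), 90 °C; then 1 M HCl to pH 3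
Reagents that add atoms: lithium hydroxide, [Li+].[OH-]
Why: Hydroxide adds to C4 of the doubly activated vinylogous ester and expels methoxide (addition–elimination) and also cleaves both aryl silyl ethers at silicon, so one operation should release the enolised β-triketone and the catechol; air is excluded to protect the catecholate, and the quaternary and bridgehead stereocentres cannot epimerise.

**Compound list**

1 | 1,3-dimethoxybenzene | COc1cccc(OC)c1 | starting material
2 | 1-bromo-3-methylbut-2-ene (prenyl bromide) | CC(C)=CCBr | starting material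
3 | (2,6-dimethoxyphenyl)lithium, formed in the flask | [Li]c1c(OC)cccc1OC | intermediate
4 | 1,3-dimethoxy-2-(3-methylbut-2-en-1-yl)benzene | COc1cccc(OC)c1CC=C(C)C | intermediate
5 | 1,5-dimethoxy-6-(3-methylbut-2-en-1-yl)cyclohexa-1,4-diene | COC1=CCC=C(OC)C1CC=C(C)C | intermediate
6 | 3-methylbut-2-en-1-ol | CC(C)=CCO | starting material
7 | [(2R)-3,3-dimethyloxiran-2-yl]methanol | OC[C@H]1OC1(C)C | intermediate
8 | [(2R)-3,3-dimethyloxiran-2-yl]methyl methanesulfonate, formed in the flask | CS(=O)(=O)OC[C@H]1OC1(C)C | intermediate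
9 | (3S)-3-(bromomethyl)-2,2-dimethyloxirane (same spatial arrangement as 7) | BrC[C@H]1OC1(C)C | intermediate
10 | [2,6-dimethoxy-1-(3-methylbut-2-en-1-yl)cyclohexa-2,5-dien-1-yl]lithium, formed in the flask | [Li]C1(CC=C(C)C)C(OC)=CCC=C1OC | intermediate
11 | 6-{[(2R)-3,3-dimethyloxiran-2-yl]methyl}-1,5-dimethoxy-6-(3-methylbut-2-en-1-yl)cyclohexa-1,4-diene | COC1=CCC=C(OC)C1(CC=C(C)C)C[C@H]2OC2(C)C | intermediate
12 | 9-O-methyl oxocarbenium triflate of 4-methoxy-8,8-dimethyl-5-prenyl-7-exo-(trimethylsilyloxy)bicyclo[3.3.1]non-3-en-9-one, formed in the flask | C[Si](C)(C)O[C@@H]1C[C@]2(CC=C(C)C)C(=[O+]C)[C@@H](CC=C2OC)C1(C)C.[O-]S(=O)(=O)C(F)(F)F | intermediate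
13 | 7,9-epoxy-4,9-dimethoxy-8,8-dimethyl-5-(3-methylbut-2-en-1-yl)bicyclo[3.3.1]non-3-ene (7R; oxygen bridge on the exo face from C7 to C9; bridgeheads as in 28) | O3[C@@H]1C[C@]2(CC=C(C)C)[C@@]3(OC)[C@@H](CC=C2OC)C1(C)C | intermediate
14 | 7,9-epoxy-4,9-dimethoxy-8,8-dimethyl-5-(3-methylbut-2-en-1-yl)bicyclo[3.3.1]non-3-en-2-one | O3[C@@H]1C[C@]2(CC=C(C)C)[C@@]3(OC)[C@@H](C(=O)C=C2OC)C1(C)C | intermediate
15 | 7-exo-hydroxy-4-methoxy-8,8-dimethyl-5-(3-methylbut-2-en-1-yl)bicyclo[3.3.1]non-3-ene-2,9-dione | O[C@@H]1C[C@]2(CC=C(C)C)C(=O)[C@@H](C(=O)C=C2OC)C1(C)C | intermediate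
16 | sodium 7-exo-alkoxide of 15, formed in the flask | [Na+].[O-][C@@H]1C[C@]2(CC=C(C)C)C(=O)[C@@H](C(=O)C=C2OC)C1(C)C | intermediate
17 | sodium O-alkyl carbonodithioate (xanthate salt) of 15, formed in the flask | [Na+].[S-]C(=S)O[C@@H]1C[C@]2(CC=C(C)C)C(=O)[C@@H](C(=O)C=C2OC)C1(C)C | intermediate
18 | O-[7-exo-4-methoxy-8,8-dimethyl-5-(3-methylbut-2-en-1-yl)-2,9-dioxobicyclo[3.3.1]non-3-en-7-yl] S-methyl carbonodithioate | CSC(=S)O[C@@H]1C[C@]2(CC=C(C)C)C(=O)[C@@H](C(=O)C=C2OC)C1(C)C | intermediate
19 | 7-exo-allyl-4-methoxy-8,8-dimethyl-5-(3-methylbut-2-en-1-yl)bicyclo[3.3.1]non-3-ene-2,9-dione | C=CC[C@@H]1C[C@]2(CC=C(C)C)C(=O)[C@@H](C(=O)C=C2OC)C1(C)C | intermediate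
20 | 4-methoxy-8,8-dimethyl-5,7-exo-bis(3-methylbut-2-en-1-yl)bicyclo[3.3.1]non-3-ene-2,9-dione | CC(C)=CC[C@@H]1C[C@]2(CC=C(C)C)C(=O)[C@@H](C(=O)C=C2OC)C1(C)C | intermediate
21 | C1 bridgehead lithium derivative of 20, formed in the flask | CC(C)=CC[C@@H]1C[C@]2(CC=C(C)C)C(=O)[C@@]([Li])(C(=O)C=C2OC)C1(C)C | intermediate
22 | 4-methoxy-8,8-dimethyl-1,5,7-exo-tris(3-methylbut-2-en-1-yl)bicyclo[3.3.1]non-3-ene-2,9-dione | CC(C)=CC[C@@H]1C[C@]2(CC=C(C)C)C(=O)[C@@](CC=C(C)C)(C(=O)C=C2OC)C1(C)C | intermediate
23 | 3,4-dihydroxybenzoic acid | O=C(O)c1ccc(O)c(O)c1 | starting material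
24 | tert-butyldimethylsilyl 3,4-bis(tert-butyldimethylsilyloxy)benzoate | CC(C)(C)[Si](C)(C)OC(=O)c1ccc(O[Si](C)(C)C(C)(C)C)c(O[Si](C)(C)C(C)(C)C)c1 | intermediate
25 | 3,4-bis(tert-butyldimethylsilyloxy)benzoyl chloride | O=C(Cl)c1ccc(O[Si](C)(C)C(C)(C)C)c(O[Si](C)(C)C(C)(C)C)c1 | intermediate
26 | C3 vinyllithium derivative of 22, formed in the flask | CC(C)=CC[C@@H]1C[C@]2(CC=C(C)C)C(=O)[C@@](CC=C(C)C)(C(=O)C([Li])=C2OC)C1(C)C | intermediate
27 | 3-[3,4-bis(tert-butyldimethylsilyloxy)benzoyl]-4-methoxy-8,8-dimethyl-1,5,7-exo-tris(3-methylbut-2-en-1-yl)bicyclo[3.3.1]non-3-ene-2,9-dione | CC(C)=CC[C@@H]1C[C@]2(CC=C(C)C)C(=O)[C@@](CC=C(C)C)(C(=O)C(C(=O)c3ccc(O[Si](C)(C)C(C)(C)C)c(O[Si](C)(C)C(C)(C)C)c3)=C2OC)C1(C)C | intermediate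
28 | aristophenone A: 3-(3,4-dihydroxybenzoyl)-4-hydroxy-8,8-dimethyl-1,5,7-exo-tris(3-methylbut-2-en-1-yl)bicyclo[3.3.1]non-3-ene-2,9-dione, (1S,5S,7R) for the tautomer drawn | CC(C)=CC[C@@H]1C[C@]2(CC=C(C)C)C(=O)[C@@](CC=C(C)C)(C(=O)C(C(=O)c3ccc(O)c(O)c3)=C2O)C1(C)C | target

**Totals**

Total step count: 16. Longest linear sequence: 12 steps (1, 2, 5–12, 15, 16; the branch through steps 3 and 4 is equally long).

**Steps most likely to fail, with fallbacks**

Step 6. The acid-sensitive bis(enol ether) may be consumed unproductively (protonolysis, coupling of an enol ether with an oxocarbenium ion of another molecule), or the two arms may not be told apart cleanly before the C1–C8 bond forms. The fallback raises the oxidation level of ring A before closure. Setting out from 11, the doubly allylic ring methylene between the two enol ether CH= carbons is oxidised (t-BuOOH, PDC, Celite, benzene) to the cross-conjugated dienone 4-{[(2R)-3,3-dimethyloxiran-2-yl]methyl}-3,5-dimethoxy-4-(3-methylbut-2-en-1-yl)cyclohexa-2,5-dien-1-one F1. This bis(vinylogous ester) is far less acid-labile and tolerates stronger promoters (TMSOTf/2,6-lutidine at higher temperature, BF3·OEt2 or formic acid). Its α-carbon should open the oxirane at C8 in the same chair-controlled, arm-selective way, and capture of the oxocarbenium ion by the C7 oxygen should then give the ketal with C2 already at the ketone level. The route is rejoined at 14, and step 7 is not needed.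

Step 12. The hindered bridgehead carbanion next to the quaternary C8 may be captured too slowly by the γ,γ-disubstituted allylic bromide, so that proton return or decay of the anion competes. The fallback uses the smaller electrophile and builds both prenyl termini together by metathesis. Setting out from 19, bridgehead lithiation (LDA, THF, −78 °C) and quenching with allyl bromide should give 1,7-exo-diallyl-4-methoxy-8,8-dimethyl-5-(3-methylbut-2-en-1-yl)bicyclo[3.3.1]non-3-ene-2,9-dione F2. Double cross-metathesis of F2 with 2-methylbut-2-ene (Grubbs II, 40 °C) then converts both allyl groups into prenyl groups. The route is rejoined at 22.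

Step 15. C-acylation of the hindered C3 vinyllithium by the electron-rich, bulky aroyl chloride may be sluggish, with proton return or attack at silicon competing. The fallback replaces acylation by carbonyl addition and oxidation. Setting out from 25, reduction with LiAlH(Ot-Bu)3 (THF, −78 °C) should give 3,4-bis(tert-butyldimethylsilyloxy)benzaldehyde F3. The vinyllithium 26, generated from 22 as in step 15, is added to F3 to give the secondary alcohol 3-{[3,4-bis(tert-butyldimethylsilyloxy)phenyl](hydroxy)methyl}-4-methoxy-8,8-dimethyl-1,5,7-exo-tris(3-methylbut-2-en-1-yl)bicyclo[3.3.1]non-3-ene-2,9-dione F4 as a mixture of carbinol epimers. Dess–Martin oxidation of F4 removes the new centre and returns the route at 27.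

**Further compounds**

F1 | step 6 | 4-{[(2R)-3,3-dimethyloxiran-2-yl]methyl}-3,5-dimethoxy-4-(3-methylbut-2-en-1-yl)cyclohexa-2,5-dien-1-one | COC1=CC(=O)C=C(OC)C1(CC=C(C)C)C[C@H]2OC2(C)C
F2 | step 12 | 1,7-exo-diallyl-4-methoxy-8,8-dimethyl-5-(3-methylbut-2-en-1-yl)bicyclo[3.3.1]non-3-ene-2,9-dione | C=CC[C@@H]1C[C@]2(CC=C(C)C)C(=O)[C@@](CC=C)(C(=O)C=C2OC)C1(C)C
F3 | step 15 | 3,4-bis(tert-butyldimethylsilyloxy)benzaldehyde | O=Cc1ccc(O[Si](C)(C)C(C)(C)C)c(O[Si](C)(C)C(C)(C)C)c1
F4 | step 15 | 3-{[3,4-bis(tert-butyldimethylsilyloxy)phenyl](hydroxy)methyl}-4-methoxy-8,8-dimethyl-1,5,7-exo-tris(3-methylbut-2-en-1-yl)bicyclo[3.3.1]non-3-ene-2,9-dione (carbinol epimers) | CC(C)=CC[C@@H]1C[C@]2(CC=C(C)C)C(=O)[C@@](CC=C(C)C)(C(=O)C(C(O)c3ccc(O[Si](C)(C)C(C)(C)C)c(O[Si](C)(C)C(C)(C)C)c3)=C2OC)C1(C)C
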